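Which flask held the most E after 1.5 h, with the same charge at four temperatures?

| flask | D | J | temperature | remark | time |
|---|---|---|---|---|---|
| winter | 1 M | 1 equiv | 66 °C | run made earlier |  |
| noon | 2 M | 1.5 equiv | 91 °C | run made earlier |  |
| south-east | 2.0 M | 1.00 equiv | 70 °C |  | 1.5 h |
| north | 2.0 M | 1.00 equiv | 100 °C |  | 1.5 h |
| south | 2.0 M | 1.00 equiv | 85 °C |  | 1.5 h |
| west | 2.0 M | 1.00 equiv | 55 °C |  | 1.5 h |

| run | time / min | E / % | D / % |
|---|---|---|---|
| winter | 8.00 | 1 | 47 |
| winter | 15.0 | 5 | 48 |
| winter | 25.0 | 3 | 44 |
| winter | 50.0 | 7 | 44 |
| winter | 90.0 | 10 | 36 |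
| noon | 3.00 | 5 | 32 |
| noon | 8.00 | 11 | 27 |
| noon | 15.0 | 15 | 19 |
| noon | 20.0 | 19 | 15 |
| noon | 30.0 | 21 | 12 |

(readings scatter by 1.5 percentage points)

- the best flask by amount of E, in percent of the D and J together charged; "all alike" if 1.5 percentage points covers them all (south-east / north / south / west / all alike)
- amount of E at the end, in percent of the D and J together charged, south-east
- amount of E at the end, in percent of the D and J together charged, north
- amount of E at the end, in percent of the D and J together charged, south
- amount of E at the end, in percent of the D and J together charged, west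

- percentages count the D that a species holds: one L counts as two
- the analysis behind the earlier runs scatters by 1.5 percentage points, standard deviation
- on the list of suspects stand: D + E -> L; D -> E; E <-> G; E -> Q; D <-> J; J -> G
- in a conversion J counts as not yet reacted

I counted turnovers. Reading D's loss as first order between the first and last readings gave a rate constant k of 0.00325 min⁻¹ in the winter run and 0.0363 min⁻¹ in the noon run, so k doubled every 7.18 K. At 91 °C the time asked held 3.27 lifetimes of D; this is the turnover count N, the time asked multiplied by k, and it doubles with k. Between the same noon readings E gained 0.800 of a point per point of D lost. D starts at 50% of the charge, so I took as my estimate of the E made directly from D that yield times 50% times (1 − e^(−N)); this estimate counts D and not J.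

| Flask | N | Lifetime of D | E from D |
|---|---|---|---|
| north | 7.79 | 11.6 min | 40.0% |
| south | 1.83 | 49.2 min | 33.6% |
| south-east | 0.431 | 209 min | 14.0% |
| west | 0.101 | 891 min | 3.85% |

South-east and west held less than one turnover, so there the estimate climbs nearly in step with N. North and south held more, so there the estimate flattens. The next rung is E's drain. In the noon run E + D fell by 4 percentage points against a scatter of 1.5 points, a weak reading that puts E's lifetime near 87.7 min. With the same doubling that is 36.8 min in north, slower than D's loss there but faster than the time asked. I could not read from the two runs whether that drain was one-way, so I let the estimate rank the flasks, with north ahead.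

The forecast differed at north and south. It named south, with 14% for south-east, 9% for north, 21% for south and 3.5% for west, reasoning that “North has consumed all its D, and E is decaying”.

The simulation gave north: 14.1% south-east, 42.3% north, 29.5% south, 3.29% west.

    D + E → L (k = 0.0110 M⁻¹ min⁻¹, Ea = 93.0 kJ mol⁻¹)
    D → E (k = 0.0840 min⁻¹, Ea = 106 kJ mol⁻¹)
    E ⇌ G (K = 0.620, k = 0.00800 min⁻¹, Ea = 107 kJ mol⁻¹, ΔH = −27.0 kJ mol⁻¹)
    E → Q (k = 0.00260 min⁻¹, Ea = 119 kJ mol⁻¹)
    D ⇌ J (K = 5.90, k = 0.0300 min⁻¹, Ea = 125 kJ mol⁻¹, ΔH = −26.0 kJ mol⁻¹)
    J → G (k = 0.0340 min⁻¹, Ea = 119 kJ mol⁻¹)
    (constants at 100 °C)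

North's E still rose, from 36.7% at 0.750 h to 42.3% at 1.50 h, above my 40.0%, with N at 7.79 and 0.25% of the D charge left. Part of the reason is G's return to E together with the short time: without that return north holds 16.0%, and left ten times as long it holds 14.5%. West repeated at 80 °C counts N = 1.13, for an estimate of 27.1%; computed, it gives 25.5%.

(The readings stem from a simulated flask for an exercise, noise included.)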